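## The problem

The target 39, the twenty-carbon gibberellin that bears the number seventeen in the A series (ent-13-hydroxygibberell-16-ene-7,19,20-trioic acid), is a 6-5-6-5 tetracycle in which cyclohexane ring A is trans-fused to cyclopentane ring B and ring B shares its C8–C9 bond with the bicyclo[3.2.1]octane made of rings C and D. Seven stereocentres have to be set (C4, C5, C6, C8, C9, C10, C13), four of them fully substituted (C4, C8, C10, C13). Three carboxyl groups sit at C7 (on C6), C19 (on C4) and C20 (on C10), the last two 1,3-diaxial on the α face of ring A. C5 lies between the two quaternary ring A carbons and can direct both, whereas C6, the only centre that could be corrected late because it is α to C7, is also the one best placed to steer the face of C8 and is therefore better fixed early in a form that cannot epimerise. The tertiary allylic C13 hydroxyl beside the C16 exocyclic methylene does not survive strong acid (Wagner–Meerwein shift of C12), the exocyclic alkene competes in any hydrogenation, and the hindered axial C19 and C20 esters resist saponification. The feature that opens the key step is that ring C is a six-membered ring whose C8–C9 bond belongs to ring B, that quaternary C8 carries C15, and that C13 carries oxygen and C16. A C9=C11–C12=C13 diene with oxygen and C16 on C13 and a C8=C14 alkene with C15 on C8, joined through C10–C5–C6, therefore map onto one cyclohexene while the tether becomes ring B.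

## Retrosynthesis

**End game, 39 ⇐ 38 ⇐ 36.** No skeletal bond is cut. The C19 and C20 methyl esters of 38 are cleaved last by SN2 attack at methyl, and the C7 acid of 38 comes from the primary alcohol of diol 36. Keeping C7 as a silyl-protected CH2O group until this point means that C6–H is never acidic before the end and that a C15 alcohol can never lactonise onto C7. The forward steps must spare the 13-hydroxy-16-ene unit, so no acid is used.

**Ring D, 36 ⇐ 35 ⇐ 34 ⇐ 33 ⇐ 31.** The C15–C16 bond is cut: iodide 33 closes ring D by 5-exo-dig radical attack on the alkyne already on C13. Against a ketone-based closure, this uses exactly the two groups the cycloaddition delivers (C15 on C8 and C16 on C13, cis). The silicon on C17 is kept on purpose: vinylsilane 34 masks the exocyclic methylene while diimide saturates C11=C12 and C1=C2 (35), and fluoride then removes it (36). Iodide 33 comes from aldehyde 31 by reduction and iodination.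

**Rings B and C, 31 ⇐ 30 (key step).** C8–C9 and C13–C14 are cut. Tricycle 31 opens to ring A compound 30, which carries the silyloxy dienyne on C10 and the 2-substituted acrolein on C5–C6. Three stereocentres and two rings are removed at once. The forward reaction must deliver ring C on the α face of ring B and a cis B/C fusion.

**Diene and dienophile, 30 ⇐ 29 ⇐ 28 ⇐ 24 + 27, and 24 ⇐ 23 ⇐ 22.** Dienol ether 30 comes from enynone 29 by γ-enolisation, and 29 from enynol 28 by oxidation. The C11=C12 bond of 28 is cut by cross metathesis into the allyl group of 24 and enynol 27 (from 25 and 26). The C8=C14 bond of 24 is cut by α-methylenation of aldehyde 23, which comes from triethylsilyl ether 22. The dienophile is completed before the ynone exists, so that the dimethylamine set free in the methylenation never meets the ynone.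

**C10, 22 ⇐ 20 ⇐ 18 ⇐ 16 ⇐ 13.** C10–C20 and C10–C9 are cut. In ketone 13 a methyl carbonate on O7 sits where only the C10 enolate can reach it. Acylation gives a β-keto δ-lactone (15) and allylation of its enolate gives 16. This solves the regiochemistry at the C1 ketone (C10 against C2) without a directed enolate, and the cis-fused lactone sets C10. The C1 oxygen is then removed through enol triflate 17 to alkene 18, and the lactone, which has meanwhile served to tell O7 from O15, is opened to 22 by way of 20.

**Ring A, 13 ⇐ 11 ⇐ 8 + 9.** C4–C5 and C2–C3 are cut: a catalytic enantioselective Diels–Alder reaction of silyloxy diene 8 with methacrolein (9) gives keto aldehyde 11 by way of 10. Methacrolein brings C4 with its methyl and carboxyl carbon, and the endo rule puts C19 cis to the C5 side chain. Setting C4 in a cycloaddition avoids a weakly controlled alkylation or conjugate addition at a carbon that already carries methyl and carboxyl.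

**C5–C6 and the C6 stereocentre, 8 ⇐ 7 ⇐ 5 + 6, and 5 ⇐ 4 ⇐ 3 ⇐ 1 + 2.** The C5=C10 bond of enone 7 is cut by cross metathesis into vinyl compound 5 and methyl vinyl ketone (6). Biscarbonate 5 comes from diol 4 and lactone 3, whose C5–C6 bond is made by asymmetric conjugate addition of a vinyl group (2) to furan-2(5H)-one (1). C6 is thus set first, with C7 as CH2O and C8–C15 as a two-carbon arm, and is configurationally stable.

## Roads not taken

Alternative 1: Domino Heck closure of rings B and D. The cut is C6–C8 and C15–C16. The substrate would be enol triflate A1: ring A with the C5=C6 enol triflate of the C7 ester and, on C10, a ring C that carries an exocyclic C8=C15 methylene and a 13-hydroxy-13-vinyl group. Zerovalent palladium, Pd(PPh3)4, would insert at C6 and add 5-exo to the C8=C15 alkene (ring B). The neopentyl C15–palladium bond would then insert 5-exo into the C13 vinyl group (ring D), and β-hydride loss would leave the C16 methylene of the 5,6-didehydro trimethyl ester A2.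
- Merits: two rings, quaternary C8 and the C16 methylene arise in one catalytic step. The neopentyl alkylpalladium cannot β-eliminate, so the cascade is well set up. No tin is used and the exocyclic alkene needs no mask. In the number of late steps this road is better than the chosen plan.
- Weak points: A2 keeps a tetrasubstituted C5=C6 alkene conjugated to the C7 ester. Its reduction must create C5 (between two quaternary carbons) and C6 from the right face while sparing the more reactive C16=C17 alkene. The face of C8 in the first insertion rests only on ring C centres, and A1 already needs rings A and C joined at a quaternary C10.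
- Comparison: the chosen plan sets C5 first and uses it for both quaternary ring A carbons, and it carries the exocyclic alkene as a vinylsilane through the one reduction. It pays with four more operations after the key step.

Alternative 2: Radical cyclisation and allylation build ring C and C10. The cut is C9–C11 and C1–C10. The substrate would be iodide A3, a spiro compound in which C8 joins the ring D cyclopentanone to a ring B cyclopentene ester. With allyltributylstannane and AIBN its primary C11 radical would add 6-exo to C9 of the C9=C10 enoate and close ring C. The C10 radical would then take an allyl group from the stannane to give tricycle A4 with C10 allyl and C4 vinyl groups, ready for a ring A metathesis.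
- Merits: the bicyclo[3.2.1]octane and the C10 quaternary centre form in one step, ring A closes by a reliable metathesis, and the C13 oxygen/C16 pattern comes from a simple ketone. This road avoids the ring A redox detour (C1 ketone, then alkene) that the chosen plan needs.
- Weak points: the C10 radical is tertiary, α to an ester and hindered, so bimolecular allyl transfer is slow and its face (C20 must end α) is not secured. Direct allylation of the C11 radical competes with the 6-exo closure. The quaternary C4 of A3 must be made on an open chain with no ring to control it, and the C16 ketone of A4 still needs methylenation beside a hindered silyl ether.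
- Comparison: the chosen plan sets C4 and C10 on a ring under the control of C5 and uses a pericyclic step for C8, C9 and C13.

Alternative 3: Ring B contraction of a steviol derivative by Wolff rearrangement. The bond formed is C5–C6. Steviol A5 would be converted into ring B diazoketone A6 (ketone carbon next to C5, diazo carbon next to C8, C20 already an ester, 13-acetate). Photolysis in methanol would shift C5 from the ketone carbon to the diazo carbon, contract ring B and trap the ketene as the C7 ester. The product would be A7, the trimethyl ester 13-acetate of the target.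
- Merits: A5 already holds rings C and D, the C13 hydroxyl, the C16 methylene and the stereocentres C4, C5, C8, C9, C10 and C13. If A6 were accessible this would be by far the shortest route, clearly better than the chosen plan in step count.
- Weak points: C20 of A5 is a methyl group, so reaching A6 means oxidising an unactivated angular methyl to a carboxyl. A6 also needs oxidation of two unfunctionalised ring B carbons. C6 arises by ketene trapping and would have to be equilibrated. It is also a partial synthesis from a diterpenoid, not a construction of the skeleton.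
- Comparison: the chosen plan is much longer, but it brings C20 in at the carboxyl oxidation level (the carbonate carbon of 5) and builds every ring from simple materials.

Key step: step 19

Assumption: atoms carry gibberellane numbers; α and β refer to the faces of the target in its usual drawing (H5, H9, C7 and C15 β; C19 and C20 α); the sense of induction of the chiral rhodium and boron catalysts (steps 1 and 6) is assigned by analogy with related substrates, and the mirror-image ligand or catalyst would be used if it proved opposite.

## Route

Step 1
Reactants: 1 furan-2(5H)-one; 2 potassium trifluoro(vinyl)borate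
Product: 3 (R)-4-vinyldihydrofuran-2(3H)-one
Conditions: [Rh(cod)2]PF6 (3 mol %), (R)-BINAP, toluene/H2O, 100 °C
Reagents that add atoms: none
Why: Rhodium-catalysed asymmetric 1,4-addition of an alkenylboron reagent to an α,β-unsaturated lactone (Hayashi–Miyaura type); the BINAP–rhodium alkenyl species adds to one enantioface and sets C6 (R).

Step 2
Reactants: 3 (R)-4-vinyldihydrofuran-2(3H)-one
Product: 4 (R)-2-vinylbutane-1,4-diol
Conditions: LiAlH4, THF, 0 °C to rt; aqueous NaOH work-up
Reagents that add atoms: none
Why: Hydride reduction of a lactone to the 1,4-diol; C6 is not next to the carbonyl and cannot epimerise.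

Step 3
Reactants: 4 (R)-2-vinylbutane-1,4-diol
Product: 5 (R)-2-vinylbutane-1,4-diyl dimethyl bis(carbonate)
Conditions: ClCO2Me, pyridine, DMAP (cat.), CH2Cl2, 0 °C to rt
Reagents that add atoms: methyl chloroformate, COC(=O)Cl
Why: Acylation of both primary alcohols; the O7 carbonate is the latent C20 carbon and the O15 carbonate is a protecting group, so the two hydroxyls need not be told apart here.

Step 4
Reactants: 5 (R)-2-vinylbutane-1,4-diyl dimethyl bis(carbonate); 6 but-3-en-2-one
Product: 7 (R,E)-2-(3-oxobut-1-en-1-yl)butane-1,4-diyl dimethyl bis(carbonate)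
Conditions: second-generation Hoveyda–Grubbs catalyst RuCl2(H2IMes)(=CH-C6H4-2-OiPr) (5 mol %), CH2Cl2, 40 °C
Reagents that add atoms: none
Why: Cross metathesis of a terminal alkene with an electron-poor vinyl ketone gives the (E)-enone and brings in C10, C1 and C2; the conditions are neutral, so the γ stereocentre C6 is safe.

Step 5
Reactants: 7 (R,E)-2-(3-oxobut-1-en-1-yl)butane-1,4-diyl dimethyl bis(carbonate)
Product: 8 (R,E)-2-[3-(tert-butyldimethylsilyloxy)buta-1,3-dien-1-yl]butane-1,4-diyl dimethyl bis(carbonate)
Conditions: TBSOTf, Et3N, CH2Cl2, −78 to 0 °C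
Reagents that add atoms: tert-butyldimethylsilyl trifluoromethanesulfonate, CC(C)(C)[Si](C)(C)OS(=O)(=O)C(F)(F)F
Why: Soft enolisation (silyl triflate and amine) of the enone at its methyl group gives the cross-conjugated 2-silyloxy diene; the tertiary γ hydrogen on C6 is not removed under these kinetic conditions.

Step 6
Reactants: 8 (R,E)-2-[3-(tert-butyldimethylsilyloxy)buta-1,3-dien-1-yl]butane-1,4-diyl dimethyl bis(carbonate); 9 2-methylprop-2-enal
Product: 11 ring A keto aldehyde (1-oxo; 4β-methyl; 4α-formyl; 5β-H; C5 side chain (R)-1,4-bis(methoxycarbonyloxy)butan-2-yl; formyl cis to the side chain), via silyl enol ether cycloadduct 10 (not isolated)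
Conditions: (R)-B-(o-tolyl) CBS-oxazaborolidine·Tf2NH (20 mol %), CH2Cl2, −78 to −40 °C; then 1 M HCl, THF, 0 °C
Reagents that add atoms: none
Why: Catalytic enantioselective Diels–Alder reaction of a 2-silyloxy diene with 2-methylacrolein bound to a chiral oxazaborolidinium cation; the diene substituents both direct C5 to C4 and C2 to C3, and the endo-formyl transition state puts C19 cis to the C5 side chain. The catalyst, not C6 with its two similar CH2 arms, is expected to select the diene face and so set C4 and C5, and any minor diastereomer would be removed at this stage or at lactone 16; acid then unmasks the C1 ketone.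

Step 7
Reactants: 11 ring A keto aldehyde
Product: 13 keto ester (4α-methoxycarbonyl; 4β-methyl; 1-oxo; side chain unchanged), via carboxylic acid 12 (not isolated)
Conditions: NaClO2, NaH2PO4, 2-methyl-2-butene, t-BuOH/H2O, 0 °C to rt; then TMSCHN2, MeOH/toluene, 0 °C
Reagents that add atoms: sodium chlorite, [Na+].[O-]Cl=O; (trimethylsilyl)diazomethane, C[Si](C)(C)C=[N+]=[N-]
Why: Pinnick oxidation of a non-enolisable aldehyde and esterification with (trimethylsilyl)diazomethane; C4 is quaternary, so no stereocentre is at risk.

Step 8
Reactants: 13 keto ester; 14 allyl bromide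
Product: 16 angular allyl keto lactone (C20(=O)–O–C7 δ-lactone cis-fused to ring A; 10β-allyl; 1-oxo; 15-O-methoxycarbonyl), via β-keto lactone 15 (not isolated)
Conditions: NaHMDS (1.1 equiv), THF, −78 to 0 °C; then allyl bromide, DMF, 0 °C to rt
Reagents that add atoms: none
Why: Intramolecular Claisen (Dieckmann-type) C-acylation of the ketone enolate by the O7 carbonate, then C-allylation of the resulting β-keto lactone enolate. The ketone enolates equilibrate, and only the C10 enolate can reach a carbonate through a six-membered transition state (the C2 enolate would need an eight-membered and the O15 carbonate a seven-membered ring), so C20 is placed regiospecifically. The allyl group enters the ring-fusion carbon from the convex face to give the cis-fused lactone, that is C9 β (cis to H5) and C20 α.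

Step 9
Reactants: 16 angular allyl keto lactone
Product: 17 enol triflate (C1(OTf)=C2)
Conditions: KHMDS, THF, −78 °C; PhNTf2, −78 to 0 °C
Reagents that add atoms: N-phenylbis(trifluoromethanesulfonimide), O=S(=O)(N(c1ccccc1)S(=O)(=O)C(F)(F)F)C(F)(F)F
Why: Enol triflate formation; C2 is the only enolisable position because C10 and C4 are quaternary.

Step 10
Reactants: 17 enol triflate
Product: 18 lactone alkene (ring A C1=C2)
Conditions: Pd(OAc)2 (5 mol %), PPh3, Bu3N, HCO2H, DMF, 60 °C
Reagents that add atoms: none
Why: Palladium-catalysed formate reduction of an enol triflate removes the C1 oxygen and leaves a C1=C2 alkene that is saturated later together with C11=C12; it also disarms the β-keto lactone against retro-Claisen cleavage.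

Step 11
Reactants: 18 lactone alkene
Product: 20 lactone triethylsilyl ether (15-OTES; lactone intact), via lactone alcohol 19 (not isolated)
Conditions: K2CO3 (0.3 equiv), MeOH, 0 °C to rt; AcOH; PPTS (cat.), CH2Cl2, rt; then TESCl, imidazole, CH2Cl2, 0 °C
Reagents that add atoms: chlorotriethylsilane, CC[Si](Cl)(CC)CC
Why: Mild methanolysis (transesterification) cleaves the unhindered primary methyl carbonate, while the δ-lactone on quaternary C10 is the more hindered acyl group and keeps O7 masked. The brief acid treatment re-closes any lactone that has opened, and silylation then gives the ether needed for step 13.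

Step 12
Reactants: 20 lactone triethylsilyl ether
Product: 22 ring A diester (10α-CO2Me; 10β-allyl; 4α-CO2Me; 4β-Me; ring A 1-ene; 7-OTBS; 15-OTES), via hydroxy diester 21 (not isolated)
Conditions: NaOMe (0.2 equiv), MeOH, 0 °C to rt; AcOH (0.2 equiv), evaporate below 20 °C; then TBSOTf, 2,6-lutidine, CH2Cl2, −78 °C
Reagents that add atoms: methanol (with sodium methoxide), CO; tert-butyldimethylsilyl trifluoromethanesulfonate, CC(C)(C)[Si](C)(C)OS(=O)(=O)C(F)(F)F
Why: Methoxide-catalysed methanolysis of the δ-lactone in neat methanol releases the C20 methyl ester and the C7 alcohol, which is silylated at once, without acid, before it can re-lactonise. C7 stays at the alcohol level so that C6–H is not acidic and no γ-lactone with C15 can form later.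

Step 13
Reactants: 22 ring A diester
Product: 23 aldehyde (C15 formyl; 7-OTBS)
Conditions: (COCl)2, DMSO, CH2Cl2, −78 to −30 °C; Et3N, −78 to 0 °C
Reagents that add atoms: none
Why: Swern conditions oxidise primary triethylsilyl ethers directly to aldehydes while tert-butyldimethylsilyl ethers survive, so C15 is unveiled in one step without a free hydroxy intermediate.

Step 14
Reactants: 23 aldehyde
Product: 24 2-substituted acrolein (C8=C14; C15 formyl)
Conditions: CH2=NMe2+ I− (Eschenmoser's salt), Et3N, CH2Cl2, rt
Reagents that add atoms: N,N-dimethylmethyleneiminium iodide, C=[N+](C)C.[I-]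
Why: Mannich reaction of the aldehyde with Eschenmoser's salt and β-elimination of dimethylamine (α-methylenation) installs C14; C6–H is only allylic, so the alkene has no conjugated position to move into.

Step 15
Reactants: 25 ethynyltrimethylsilane; 26 acrolein
Product: 27 5-(trimethylsilyl)pent-1-en-4-yn-3-ol (racemic)
Conditions: n-BuLi, THF, −78 °C; acrolein, −78 °C; then H2O
Reagents that add atoms: none
Why: 1,2-Addition of lithium (trimethylsilyl)acetylide to acrolein; the carbinol carbon (C13) is oxidised in step 17, so its configuration does not matter.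

Step 16
Reactants: 24 2-substituted acrolein; 27 5-(trimethylsilyl)pent-1-en-4-yn-3-ol
Product: 28 enynol (C11=C12 E; C13 carbinol as both epimers)
Conditions: second-generation Hoveyda–Grubbs catalyst RuCl2(H2IMes)(=CH-C6H4-2-OiPr) (10 mol %), 27 (3 equiv), CH2Cl2, 40 °C
Reagents that add atoms: none
Why: Cross metathesis of the terminal allyl group with a secondary allylic alcohol gives the (E)-alkene; the 1,1-disubstituted enal, the cyclohexene and the bulky silyl alkyne are poor metathesis partners and should stay spectators.

Step 17
Reactants: 28 enynol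
Product: 29 enynone (C13 ketone)
Conditions: Dess–Martin periodinane, NaHCO3, CH2Cl2, 0 °C to rt
Reagents that add atoms: none
Why: Dess–Martin oxidation of the allylic and propargylic secondary alcohol gives the cross-conjugated enynone; the enal and the silyl ether are stable to the buffered reagent.

Step 18
Reactants: 29 enynone
Product: 30 silyloxy dienyne (C9=C11 E; C12=C13 E with OTBS outside and alkyne inside)
Conditions: TBSOTf, Et3N, CH2Cl2, −78 to 0 °C
Reagents that add atoms: tert-butyldimethylsilyl trifluoromethanesulfonate, CC(C)(C)[Si](C)(C)OS(=O)(=O)C(F)(F)F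
Why: Soft γ-enolisation of the enone (O-silylation, then loss of a C9 hydrogen). The s-trans enynone conformer, favoured because the alkyne is slim, gives the (E)-enol ether with oxygen outside and alkyne inside, and C9=C11 forms trans. The enal has no enolisable hydrogen, and any (Z)-enol ether would be a much poorer diene and could be hydrolysed back to 29.

Step 19
Reactants: 30 silyloxy dienyne
Product: 31 tricyclic aldehyde (rings A, B and C; C8 formyl β; 9β-H; 13-OTBS and 13-alkynyl with C16 cis to C15; C11=C12)
Conditions: toluene (0.005 M), BHT (cat.), sealed tube, 110–130 °C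
Reagents that add atoms: none
Why: A concerted, asynchronous thermal [4+2] cycloaddition (diene HOMO, enal LUMO) joins C9 to C8 and C13 to C14; the closest known reaction type is the intramolecular Diels–Alder reaction of 1,3,8-nonatrienes that carry silyloxy dienes, where a three-atom tether overrides the intermolecular regiochemical preference. Ring C is the new six-membered cycloaddition ring, and ring B closes as the five-membered tether ring in the fused mode, the only one a C10–C5–C6 tether allows. C13 follows from the diene geometry: the inside alkynyl group and the inside H9 end cis, so C16 lies on the face of H9. C8 is controlled by C6: allylic strain keeps H6 in the plane of the C8=C14 bond, the tether carbon C5 on the diene side and the CH2OTBS arm on the far side, so that C15 ends cis to C7 (both β). C9 follows from the tether-endo, formyl-exo transition state that gives the cis B/C fusion, in which the diene lies pseudo-equatorial on the forming trans-fused ring B, cis to the axial C20 ester. The step therefore needs facial selectivity (ring C on the α face of ring B) and cis fusion; the first rests on the early-set, non-epimerisable C6 centre and the trans-diequatorial arms on ring A, the second on the short tether. The mismatched polarity (the donor-bearing C13 bonds to the β-carbon C14) costs rate, which intramolecularity and heat should make up; high dilution and a radical inhibitor suppress dimerisation of the acrolein.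

Step 20
Reactants: 31 tricyclic aldehyde
Product: 32 neopentyl alcohol (C15 CH2OH)
Conditions: NaBH4, MeOH/THF, −20 to 0 °C
Reagents that add atoms: none
Why: Borohydride reduces the aldehyde and leaves the hindered methyl esters; because C7 is a silyl ether the new C15 alcohol cannot lactonise.

Step 21
Reactants: 32 neopentyl alcohol
Product: 33 iodide (C15 CH2I)
Conditions: I2, PPh3, imidazole, toluene, 70 °C
Reagents that add atoms: iodine, II
Why: Appel-type iodination of a primary alcohol with triphenylphosphine, iodine and imidazole; the neopentyl position makes the displacement slow, hence the warm conditions.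

Step 22
Reactants: 33 iodide
Product: 34 tetracyclic vinylsilane (ring D closed; C16=C17H–SiMe3 with silicon cis to C13)
Conditions: Bu3SnH (slow addition), AIBN (cat.), benzene, 80 °C
Reagents that add atoms: none
Why: Tin hydride-mediated 5-exo-dig radical cyclisation of the primary C15 radical onto the silyl alkyne held cis on C13 forms C15–C16; the ring alkenes would need a 5-endo closure or a closure across the trans-disposed C10 and should not compete. Hydrogen transfer to the vinyl radical from the less hindered C15 side should place silicon cis to C13, and the vinylsilane is a masked exocyclic methylene.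

Step 23
Reactants: 34 tetracyclic vinylsilane
Product: 35 saturated vinylsilane (C11–C12 and C1–C2 reduced)
Conditions: 2-nitrobenzenesulfonylhydrazide (excess), Et3N, CH2Cl2, rt
Reagents that add atoms: none
Why: Diimide reduces the two cis-disubstituted ring alkenes and leaves the hindered trisubstituted vinylsilane, which is why the exocyclic alkene is carried as its silane through this step.

Step 24
Reactants: 35 saturated vinylsilane
Product: 36 diol (13-OH; 7-OH; C16 methylene; 19,20-dimethyl ester)
Conditions: TBAF (6 equiv), THF/DMSO, 60–70 °C
Reagents that add atoms: none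
Why: Fluoride removes both silyl ethers, and the C13 alkoxide then attacks the cis-disposed vinyl silicon (1,4 carbon-to-oxygen silyl shift, Brook type), so protodesilylation occurs without the acid that the 13-hydroxy-16-ene unit would not tolerate.

Step 25
Reactants: 36 diol
Product: 38 19,20-dimethyl ester of triacid 39 (C7 carboxylic acid free), via C7 aldehyde 37 (not isolated)
Conditions: TEMPO (cat.), PhI(OAc)2, CH2Cl2, rt; then NaClO2, NaH2PO4, 2-methyl-2-butene, t-BuOH/H2O
Reagents that add atoms: sodium chlorite, [Na+].[O-]Cl=O
Why: TEMPO with iodobenzene diacetate oxidises only the primary alcohol to the aldehyde, and buffered chlorite with an alkene scavenger takes it to the acid; if C6 epimerised at the aldehyde stage, the natural arrangement (C7 trans to C4) is expected to be the more stable one.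

Step 26
Reactants: 38 19,20-dimethyl ester of triacid 39
Product: 39 ent-13-hydroxygibberell-16-ene-7,19,20-trioic acid (the target)
Conditions: n-PrSLi (excess), HMPA, 50 °C; then dilute HCl
Reagents that add atoms: none
Why: SN2 demethylation by thiolate in a dipolar aprotic solvent attacks the methyl carbons of the two hindered axial esters, not the shielded carbonyls, and avoids forcing saponification and strong acid.

## Compound list

1 | furan-2(5H)-one | O=C1OCC=C1 | starting material
2 | potassium trifluoro(vinyl)borate | C=C[B-](F)(F)F.[K+] | starting material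
3 | (R)-4-vinyldihydrofuran-2(3H)-one | C=C[C@@H]1COC(=O)C1 | intermediate
4 | (R)-2-vinylbutane-1,4-diol | C=C[C@H](CO)CCO | intermediate
5 | (R)-2-vinylbutane-1,4-diyl dimethyl bis(carbonate) | C=C[C@H](COC(=O)OC)CCOC(=O)OC | intermediate
6 | but-3-en-2-one (methyl vinyl ketone) | CC(=O)C=C | starting material
7 | (R,E)-2-(3-oxobut-1-en-1-yl)butane-1,4-diyl dimethyl bis(carbonate) | CC(=O)/C=C/[C@H](COC(=O)OC)CCOC(=O)OC | intermediate
8 | (R,E)-2-[3-(tert-butyldimethylsilyloxy)buta-1,3-dien-1-yl]butane-1,4-diyl dimethyl bis(carbonate) | C=C(O[Si](C)(C)C(C)(C)C)/C=C/[C@H](COC(=O)OC)CCOC(=O)OC | intermediate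
9 | 2-methylprop-2-enal (methacrolein) | CC(=C)C=O | starting material
10 | silyl enol ether cycloadduct (1-OTBS cyclohex-1(10)-ene; 4α-formyl-4β-methyl; 5β-H) | CC(C)(C)[Si](C)(C)OC1=C[C@H]([C@H](COC(=O)OC)CCOC(=O)OC)[C@](C)(C=O)CC1 | intermediate
11 | ring A keto aldehyde (1-oxo; 4α-formyl-4β-methyl; 5β-H; formyl cis to side chain) | O=C1CC[C@@](C)(C=O)[C@H](C1)[C@H](COC(=O)OC)CCOC(=O)OC | intermediate
12 | keto acid (C19 carboxylic acid) | O=C1CC[C@@](C)(C(=O)O)[C@H](C1)[C@H](COC(=O)OC)CCOC(=O)OC | intermediate
13 | keto ester (C19 methyl ester) | O=C1CC[C@@](C)(C(=O)OC)[C@H](C1)[C@H](COC(=O)OC)CCOC(=O)OC | intermediate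
14 | allyl bromide | C=CCBr | starting material
15 | β-keto δ-lactone (C20(=O)–O–C7; C10–H, enolisable) | O=C1CC[C@@](C)(C(=O)OC)[C@H]2[C@@H](CCOC(=O)OC)COC(=O)C12 | intermediate
16 | angular allyl keto lactone (10β-allyl; cis-fused lactone; 1-oxo) | C=CC[C@@]12C(=O)OC[C@H](CCOC(=O)OC)[C@@H]1[C@](C)(C(=O)OC)CCC2=O | intermediate
17 | enol triflate (C1(OTf)=C2) | C=CC[C@@]12C(=O)OC[C@H](CCOC(=O)OC)[C@@H]1[C@](C)(C(=O)OC)CC=C2OS(=O)(=O)C(F)(F)F | intermediate
18 | lactone alkene (ring A 1-ene; 15-O-methoxycarbonyl) | C=CC[C@@]12C(=O)OC[C@H](CCOC(=O)OC)[C@@H]1[C@](C)(C(=O)OC)CC=C2 | intermediate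
19 | lactone alcohol (15-OH) | C=CC[C@@]12C(=O)OC[C@H](CCO)[C@@H]1[C@](C)(C(=O)OC)CC=C2 | intermediate
20 | lactone triethylsilyl ether (15-OTES) | C=CC[C@@]12C(=O)OC[C@H](CCO[Si](CC)(CC)CC)[C@@H]1[C@](C)(C(=O)OC)CC=C2 | intermediate
21 | hydroxy diester (7-OH; 15-OTES; C19 and C20 methyl esters) | C=CC[C@]1(C(=O)OC)C=CC[C@@](C)(C(=O)OC)[C@H]1[C@H](CO)CCO[Si](CC)(CC)CC | intermediate
22 | ring A diester (7-OTBS; 15-OTES; 10β-allyl; ring A 1-ene) | C=CC[C@]1(C(=O)OC)C=CC[C@@](C)(C(=O)OC)[C@H]1[C@H](CO[Si](C)(C)C(C)(C)C)CCO[Si](CC)(CC)CC | intermediate
23 | aldehyde (C15 formyl; 7-OTBS) | C=CC[C@]1(C(=O)OC)C=CC[C@@](C)(C(=O)OC)[C@H]1[C@H](CO[Si](C)(C)C(C)(C)C)CC=O | intermediate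
24 | 2-substituted acrolein (C8=C14; C15 formyl) | C=CC[C@]1(C(=O)OC)C=CC[C@@](C)(C(=O)OC)[C@H]1[C@H](CO[Si](C)(C)C(C)(C)C)C(=C)C=O | intermediate
25 | ethynyltrimethylsilane | C#C[Si](C)(C)C | starting material
26 | acrolein | C=CC=O | starting material
27 | 5-(trimethylsilyl)pent-1-en-4-yn-3-ol (racemic) | C=CC(O)C#C[Si](C)(C)C | intermediate
28 | enynol (C11=C12 E; C13 carbinol, both epimers) | C[Si](C)(C)C#CC(O)/C=C/C[C@]1(C(=O)OC)C=CC[C@@](C)(C(=O)OC)[C@H]1[C@H](CO[Si](C)(C)C(C)(C)C)C(=C)C=O | intermediate
29 | enynone (C13 ketone) | C[Si](C)(C)C#CC(=O)/C=C/C[C@]1(C(=O)OC)C=CC[C@@](C)(C(=O)OC)[C@H]1[C@H](CO[Si](C)(C)C(C)(C)C)C(=C)C=O | intermediate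
30 | silyloxy dienyne, precursor of the key step | C=C(C=O)[C@@H](CO[Si](C)(C)C(C)(C)C)[C@H]1[C@@](C(=O)OC)(C=CC[C@@]1(C)C(=O)OC)/C=C/C=C(/O[Si](C)(C)C(C)(C)C)C#C[Si](C)(C)C | intermediate
31 | tricyclic aldehyde, product of the key step | O=C[C@]12C[C@](O[Si](C)(C)C(C)(C)C)(C#C[Si](C)(C)C)C=C[C@H]1[C@]1(C(=O)OC)C=CC[C@@](C)(C(=O)OC)[C@H]1[C@@H]2CO[Si](C)(C)C(C)(C)C | intermediate
32 | neopentyl alcohol (C15 CH2OH) | OC[C@]12C[C@](O[Si](C)(C)C(C)(C)C)(C#C[Si](C)(C)C)C=C[C@H]1[C@]1(C(=O)OC)C=CC[C@@](C)(C(=O)OC)[C@H]1[C@@H]2CO[Si](C)(C)C(C)(C)C | intermediate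
33 | iodide (C15 CH2I) | IC[C@]12C[C@](O[Si](C)(C)C(C)(C)C)(C#C[Si](C)(C)C)C=C[C@H]1[C@]1(C(=O)OC)C=CC[C@@](C)(C(=O)OC)[C@H]1[C@@H]2CO[Si](C)(C)C(C)(C)C | intermediate
34 | tetracyclic vinylsilane (silicon cis to C13; 1-ene and 11-ene) | C[Si](C)(C)/C=C1/C[C@]23C[C@@]1(O[Si](C)(C)C(C)(C)C)C=C[C@H]2[C@]1(C(=O)OC)C=CC[C@@](C)(C(=O)OC)[C@H]1[C@@H]3CO[Si](C)(C)C(C)(C)C | intermediate
35 | saturated vinylsilane | C[Si](C)(C)/C=C1/C[C@]23C[C@@]1(O[Si](C)(C)C(C)(C)C)CC[C@H]2[C@]1(C(=O)OC)CCC[C@@](C)(C(=O)OC)[C@H]1[C@@H]3CO[Si](C)(C)C(C)(C)C | intermediate
36 | diol (13-OH; 7-OH; C16 methylene; 19,20-dimethyl ester) | C=C1C[C@]23C[C@@]1(O)CC[C@H]2[C@]1(C(=O)OC)CCC[C@@](C)(C(=O)OC)[C@H]1[C@@H]3CO | intermediate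
37 | C7 aldehyde | C=C1C[C@]23C[C@@]1(O)CC[C@H]2[C@]1(C(=O)OC)CCC[C@@](C)(C(=O)OC)[C@H]1[C@@H]3C=O | intermediate
38 | 19,20-dimethyl ester of triacid 39 (C7 carboxylic acid free) | C=C1C[C@]23C[C@@]1(O)CC[C@H]2[C@]1(C(=O)OC)CCC[C@@](C)(C(=O)OC)[C@H]1[C@@H]3C(=O)O | intermediate
39 | ent-13-hydroxygibberell-16-ene-7,19,20-trioic acid (the gibberellin numbered seventeen in the A series) | C=C1C[C@]23C[C@@]1(O)CC[C@H]2[C@]1(C(=O)O)CCC[C@@](C)(C(=O)O)[C@H]1[C@@H]3C(=O)O | target

## Count and risks

Total steps: 26. Longest linear sequence: 25 steps (steps 1–14 and 16–26; step 15 makes the side fragment 27).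

**Step 19 (key step).** The most likely failure is poor facial discrimination, which would place ring C on the β face of ring B (the C8/C9/C13-epimeric series) beside 31. The control elements are an allylic-strain preference at C6 and a conformational preference of the forming ring B, and both are modest at 110 °C. A slow reaction, caused by the mismatched polarity and the inside alkyne, would in turn expose the silyl dienol ether to hydrolysis. The fallback locks C15 to C7 covalently; it sets out from 24 and returns at 32. HF·pyridine removes the silyl ether of 24 and the freed C7 hydroxyl adds to the C15 aldehyde to give the lactol F1, which is oxidised (TEMPO, PhI(OAc)2) to the α-methylene-γ-butyrolactone F2. Cross metathesis with 27 gives the enynol lactone F3, Dess–Martin oxidation the enynone lactone F4, and TBSOTf with Et3N the silyloxy dienyne lactone F5. Heating F5 gives the lactone cycloadduct F6: the cis-fused five-membered lactone forces C15 and C7 onto the same face, so C6 fixes C8 directly, and the lactone carbonyl activates the alkene. LiBH4, which should spare the two hindered tertiary methyl esters, opens the lactone to the diol F7, and silylation of the less hindered C7 hydroxyl (TBSCl, imidazole) gives 32.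

**Step 8.** The angular allylation may suffer from O-allylation or from weak convex-face bias of the bicyclic enolate, which would erode the configuration at C10. The fallback sets out from 15 (isolated by quenching the cyclisation before allyl bromide is added) and returns at 16. The allyl group is delivered by palladium-catalysed asymmetric allylic alkylation (Pd2(dba)3, a chiral bis(2-diphenylphosphinobenzoyl)diamine ligand, allyl acetate, amine base), so that the ligand, not the substrate, selects the face of the β-keto lactone enolate. No compound outside the compound list is made (F0).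

**Step 12.** The methanolysis is an equilibrium: the cis-fused δ-lactone on quaternary C10 may be favoured over the open hydroxy ester, or re-lactonisation may outrun the silylation. The fallback opens the lactone irreversibly as a carboxylate; it sets out from 20 and returns at 22. LiOH in aqueous THF at room temperature opens 20 to the lithium salt of the hydroxy acid F8 (the hindered C19 ester and the triethylsilyl ether should survive). Without acidification, TBSCl and imidazole in DMF silylate both the C7 hydroxyl and the carboxylate to give the silyl ether silyl ester F9. K2CO3 in aqueous methanol at 0 °C cleaves only the silyl ester to the silyloxy acid F10, which can no longer lactonise, and (trimethylsilyl)diazomethane gives 22.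

**Step 16.** The ruthenium carbene may be trapped by the silyl alkyne of 27 (enyne metathesis), or homodimerisation of 27 may dominate and leave the hindered allyl group of 24 untouched. The fallback builds the enynone stepwise before the dienophile; it sets out from 22 and returns at 29. Cross metathesis of 22 with crotonaldehyde gives the enal F11, and lithium (trimethylsilyl)acetylide at −78 °C gives the propargylic alcohol F12. Swern oxidation converts the secondary alcohol and the primary triethylsilyl ether at once into the keto aldehyde F13, and methylenation with Eschenmoser's salt (kept in excess so that no free dimethylamine meets the ynone) gives 29.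

**Step 21.** Substitution at the neopentyl C15 is slow, and forcing it risks loss of the silyl ethers or incomplete conversion. The fallback generates the same radical without a substitution; it sets out from 32 and returns at 34. Phenyl chlorothionoformate and pyridine give the O-phenyl thionocarbonate F14. Bu3SnH with 1,1′-azobis(cyclohexanecarbonitrile) in toluene at 110 °C (Barton–McCombie-type fragmentation, which needs the higher temperature for a primary C–O bond) releases the C15 radical, which cyclises to 34.

**Step 24.** Alkoxide-assisted protodesilylation only works for the vinylsilane isomer with silicon cis to C13; any trans isomer from step 22 would keep its silicon, and harsher fluoride conditions may attack the esters. The fallback avoids the vinylsilane by reordering; it sets out from 33 and returns at 36. Diimide reduction of 33 (the hindered silyl alkyne should survive) gives the saturated iodide F15, and K2CO3 in methanol removes the alkynyl silicon to give the terminal alkyne F16. Bu3SnH with AIBN closes ring D directly to the exocyclic methylene bis(silyl ether) F17, and TBAF gives 36.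

## Further compounds

F1 | step 19 | lactol (C15(OH)–O–C7, both C15 epimers; C8=C14) on ring A diester | C=CC[C@]1(C(=O)OC)C=CC[C@@](C)(C(=O)OC)[C@H]1[C@@H]1COC(O)C1=C
F2 | step 19 | α-methylene-γ-butyrolactone (C15(=O)–O–C7; C8=C14) on ring A diester | C=CC[C@]1(C(=O)OC)C=CC[C@@](C)(C(=O)OC)[C@H]1[C@@H]1COC(=O)C1=C
F3 | step 19 | enynol lactone (C13 carbinol, both epimers) | C[Si](C)(C)C#CC(O)/C=C/C[C@]1(C(=O)OC)C=CC[C@@](C)(C(=O)OC)[C@H]1[C@@H]1COC(=O)C1=C
F4 | step 19 | enynone lactone | C[Si](C)(C)C#CC(=O)/C=C/C[C@]1(C(=O)OC)C=CC[C@@](C)(C(=O)OC)[C@H]1[C@@H]1COC(=O)C1=C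
F5 | step 19 | silyloxy dienyne lactone | C=C1C(=O)OC[C@H]1[C@H]1[C@@](C(=O)OC)(C=CC[C@@]1(C)C(=O)OC)/C=C/C=C(/O[Si](C)(C)C(C)(C)C)C#C[Si](C)(C)C
F6 | step 19 | lactone cycloadduct (C15(=O)–O–C7 lactone cis-fused on ring B) | O=C1OC[C@@H]2[C@]13C[C@](O[Si](C)(C)C(C)(C)C)(C#C[Si](C)(C)C)C=C[C@H]3[C@]3(C(=O)OC)C=CC[C@@](C)(C(=O)OC)[C@@H]23
F7 | step 19 | diol (15-OH; 7-OH) | OC[C@]12C[C@](O[Si](C)(C)C(C)(C)C)(C#C[Si](C)(C)C)C=C[C@H]1[C@]1(C(=O)OC)C=CC[C@@](C)(C(=O)OC)[C@H]1[C@@H]2CO
F0 | step 8 | none | none
F8 | step 12 | hydroxy acid (C20 carboxylic acid; 7-OH; 15-OTES) | C=CC[C@]1(C(=O)O)C=CC[C@@](C)(C(=O)OC)[C@H]1[C@H](CO)CCO[Si](CC)(CC)CC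
F9 | step 12 | silyl ether silyl ester (C20 CO2TBS; 7-OTBS; 15-OTES) | C=CC[C@]1(C(=O)O[Si](C)(C)C(C)(C)C)C=CC[C@@](C)(C(=O)OC)[C@H]1[C@H](CO[Si](C)(C)C(C)(C)C)CCO[Si](CC)(CC)CC
F10 | step 12 | silyloxy acid (C20 carboxylic acid; 7-OTBS; 15-OTES) | C=CC[C@]1(C(=O)O)C=CC[C@@](C)(C(=O)OC)[C@H]1[C@H](CO[Si](C)(C)C(C)(C)C)CCO[Si](CC)(CC)CC
F11 | step 16 | enal (C13 formyl; 15-OTES; 7-OTBS) | O=C/C=C/C[C@]1(C(=O)OC)C=CC[C@@](C)(C(=O)OC)[C@H]1[C@H](CO[Si](C)(C)C(C)(C)C)CCO[Si](CC)(CC)CC
F12 | step 16 | propargylic alcohol (C13 carbinol, both epimers; 15-OTES) | C[Si](C)(C)C#CC(O)/C=C/C[C@]1(C(=O)OC)C=CC[C@@](C)(C(=O)OC)[C@H]1[C@H](CO[Si](C)(C)C(C)(C)C)CCO[Si](CC)(CC)CC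
F13 | step 16 | keto aldehyde (C13 ynone; C15 formyl) | C[Si](C)(C)C#CC(=O)/C=C/C[C@]1(C(=O)OC)C=CC[C@@](C)(C(=O)OC)[C@H]1[C@H](CO[Si](C)(C)C(C)(C)C)CC=O
F14 | step 21 | O-phenyl thionocarbonate of 32 | S=C(Oc1ccccc1)OC[C@]12C[C@](O[Si](C)(C)C(C)(C)C)(C#C[Si](C)(C)C)C=C[C@H]1[C@]1(C(=O)OC)C=CC[C@@](C)(C(=O)OC)[C@H]1[C@@H]2CO[Si](C)(C)C(C)(C)C
F15 | step 24 | saturated iodide with silyl alkyne | IC[C@]12C[C@](O[Si](C)(C)C(C)(C)C)(C#C[Si](C)(C)C)CC[C@H]1[C@]1(C(=O)OC)CCC[C@@](C)(C(=O)OC)[C@H]1[C@@H]2CO[Si](C)(C)C(C)(C)C
F16 | step 24 | saturated iodide with terminal alkyne | IC[C@]12C[C@](O[Si](C)(C)C(C)(C)C)(C#C)CC[C@H]1[C@]1(C(=O)OC)CCC[C@@](C)(C(=O)OC)[C@H]1[C@@H]2CO[Si](C)(C)C(C)(C)C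
F17 | step 24 | exocyclic methylene bis(silyl ether) | C=C1C[C@]23C[C@@]1(O[Si](C)(C)C(C)(C)C)CC[C@H]2[C@]1(C(=O)OC)CCC[C@@](C)(C(=O)OC)[C@H]1[C@@H]3CO[Si](C)(C)C(C)(C)C
A1 | alternative 1 | enol triflate with C8=C15 methylene and 13-hydroxy-13-vinyl ring C (domino Heck substrate) | C=C[C@]1(O)CC[C@H](C(=C)C1)[C@]1(C(=O)OC)CCC[C@@](C)(C(=O)OC)/C1=C(/OS(=O)(=O)C(F)(F)F)C(=O)OC
A2 | alternative 1 | trimethyl ent-13-hydroxygibberella-5,16-diene-7,19,20-trioate (5,6-didehydro trimethyl ester of the target) | C=C1C[C@]23C[C@@]1(O)CC[C@H]2[C@]1(C(=O)OC)CCC[C@@](C)(C(=O)OC)C1=C3C(=O)OC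
A3 | alternative 2 | spiro iodide (ring D ketone with 13-OTBS and 2-iodoethyl; ring B C9=C10 enoate) | O=C1C[C@]2(C[C@@]1(O[Si](C)(C)C(C)(C)C)CCI)C=C(C(=O)OC)[C@H]([C@@H]2C(=O)OC)[C@@](C)(C=C)C(=O)OC
A4 | alternative 2 | ring B–C–D tricycle with C10 allyl and C4 vinyl groups | O=C1C[C@]23C[C@@]1(O[Si](C)(C)C(C)(C)C)CC[C@H]2[C@@](CC=C)(C(=O)OC)[C@H]([C@@H]3C(=O)OC)[C@@](C)(C=C)C(=O)OC
A5 | alternative 3 | steviol | C=C1C[C@]23C[C@@]1(O)CC[C@H]2[C@]1(C)CCC[C@@](C)(C(=O)O)[C@H]1CC3
A6 | alternative 3 | ring B diazoketone (ketone carbon next to C5; diazo carbon next to C8; 19,20-dimethyl ester; 13-acetate) | C=C1C[C@]23C[C@@]1(OC(C)=O)CC[C@H]2[C@]1(C(=O)OC)CCC[C@@](C)(C(=O)OC)[C@H]1C(=O)C3=[N+]=[N-]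
A7 | alternative 3 | trimethyl ent-13-acetoxygibberell-16-ene-7,19,20-trioate (trimethyl ester 13-acetate of the target) | C=C1C[C@]23C[C@@]1(OC(C)=O)CC[C@H]2[C@]1(C(=O)OC)CCC[C@@](C)(C(=O)OC)[C@H]1[C@@H]3C(=O)OC
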